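## Retrosynthetic overview

1. The target 14 comes from boronate 13 by one fluoride treatment that removes three aryl silyl ethers and the boron bridge.
2. Boronate 13 comes from epoxy aldehyde 4 and triol 10 in a single flask: the C4–C4a bond (magnesium-chelate ortho-hydroxyalkylation), then the O1–C2 bond (6-endo oxirane opening, closing ring C), then the O4–B–O5 bridge (dioxaborinine ring).
3. Epoxy aldehyde 4 carries all the stereochemical information. It comes from organocatalytic epoxidation of enal 3, made by Wittig homologation of silylated gallaldehyde 2.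
4. Triol 10 comes from syringic acid 5 by dibromination, carboxylate-assisted copper hydroxylation and loss of CO2.
5. Ring order: rings A and B are bought; ring C and the temporary boron ring close together in step 6.

Assumption: the SMILES is read as (2R,3S,4R), i.e. 2,3-trans-3,4-trans; flavan numbering (O1, C2, C3, C4, C4a, C5–C8, C8a) is used; TBS = tert-butyldimethylsilyl.

## Route

Step 1
Reactants: 1 3,4,5-trihydroxybenzaldehyde
Product: 2 3,4,5-tris(tert-butyldimethylsilyloxy)benzaldehyde
Conditions: TBSCl (3.6 equiv), imidazole (7 equiv), DMF, 0 °C to rt, N2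
Reagents that add atoms: tert-butyldimethylsilyl chloride, CC(C)(C)[Si](C)(C)Cl
Why: Imidazole-promoted silylation of phenols masks the oxidation-prone pyrogallol as aryl silyl ethers that fluoride later removes without acid, base or hydrogen.

Step 2
Reactants: 2 3,4,5-tris(tert-butyldimethylsilyloxy)benzaldehyde
Product: 3 (2E)-3-[3,4,5-tris(tert-butyldimethylsilyloxy)phenyl]prop-2-enal
Conditions: Ph3P=CHCHO (1.15 equiv), toluene, 80 °C
Reagents that add atoms: (triphenylphosphoranylidene)acetaldehyde, O=CC=P(c1ccccc1)(c1ccccc1)c1ccccc1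
Why: Wittig olefination with a stabilised ylide gives the E-enal in one step, and near-stoichiometric ylide limits further homologation.

Step 3
Reactants: 3 (2E)-3-[3,4,5-tris(tert-butyldimethylsilyloxy)phenyl]prop-2-enal
Product: 4 (2R,3S)-3-[3,4,5-tris(tert-butyldimethylsilyloxy)phenyl]oxirane-2-carbaldehyde (trans)
Conditions: H2O2 (35% aq., 1.3 equiv), (R)-2-{bis[3,5-bis(trifluoromethyl)phenyl](trimethylsilyloxy)methyl}pyrrolidine (10 mol %), CH2Cl2, rt; short silica filtration, used at once
Reagents that add atoms: hydrogen peroxide, OO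
Why: Organocatalytic (Jørgensen-type) iminium/enamine epoxidation of an enal: the silyloxydiarylmethyl group of the R catalyst shields one face of the E-iminium ion, so hydroperoxide adds to the open Re face of C-3 and the enamine closes the oxirane on the same face, setting both centres as trans-(2R,3S); this catalyst sense is derived from the steric-shielding model, and the antipodal catalyst would give the enantiomer.

Step 4
Reactants: 5 syringic acid (4-hydroxy-3,5-dimethoxybenzoic acid)
Product: 7 4-acetoxy-2,6-dibromo-3,5-dimethoxybenzoic acid, via 4-acetoxy-3,5-dimethoxybenzoic acid 6 (not isolated)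
Conditions: Ac2O (1.5 equiv), H2SO4 (cat.), AcOH, 60 °C; then Br2 (2.5 equiv), rt to 50 °C
Reagents that add atoms: acetic anhydride, CC(=O)OC(C)=O; bromine, BrBr
Why: O-acetylation suppresses ipso attack para to the phenol (bromodecarboxylation), so electrophilic aromatic bromination is steered by the two methoxy groups to the only free positions, each ortho to one OMe and para to the other.

Step 5
Reactants: 7 4-acetoxy-2,6-dibromo-3,5-dimethoxybenzoic acid
Product: 10 2,4-dimethoxybenzene-1,3,5-triol, via 2,6-dibromo-4-hydroxy-3,5-dimethoxybenzoic acid 8 (not isolated), via 2,4,6-trihydroxy-3,5-dimethoxybenzoic acid 9 (not isolated)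
Conditions: NaOH (8 equiv), Cu2O (10 mol %), degassed H2O, 100 °C, Ar; then HCl to pH 1, 70 °C; work-up under Ar
Reagents that add atoms: sodium hydroxide, [Na+].[OH-]
Why: Ullmann-type, carboxylate-assisted copper hydroxylation of ortho-bromobenzoic acids replaces both bromides after the acetate is saponified, and the resulting phloroglucinol-type carboxylic acid loses CO2 by ipso-protonation on warming in acid, so the carboxyl group blocks the para position in step 4, activates the bromides here and then leaves without trace.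

Step 6
Reactants: 4 (2R,3S)-3-[3,4,5-tris(tert-butyldimethylsilyloxy)phenyl]oxirane-2-carbaldehyde; 10 2,4-dimethoxybenzene-1,3,5-triol
Product: 13 O-4/O-5 cyclic phenylboronate of (2R,3S,4R)-6,8-dimethoxy-2-[3,4,5-tris(tert-butyldimethylsilyloxy)phenyl]chromane-3,4,5,7-tetrol (2-phenyl-4H-1,3,2-benzodioxaborinine ring peri-fused to the chromane; 3-OH and 7-OH free), via epoxy alcohol 11 (not isolated), via silylated flavan-3,4-diol 12 (not isolated)
Conditions: 10, Bu2Mg (1.0 equiv, heptane), CH2Cl2/toluene, 0 °C, Ar; add 4 (1.0 equiv), −30 °C to rt; then AcOH (2 equiv), PhB(OH)2 (1.05 equiv), 4 Å molecular sieves, rt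
Reagents that add atoms: phenylboronic acid, OB(O)c1ccccc1
Why: Proposed new method: the halide-free magnesium phenolate of 10 holds the aldehyde oxygen and the oxirane oxygen of 4 in a five-membered chelate and delivers its only free ring carbon through the ortho-specific six-membered transition state known from the Casiraghi magnesium-phenolate hydroxyalkylation of alpha-oxygenated aldehydes, attacking the carbonyl face anti to the oxirane ring carbon (Cram chelate) to set C-4 as R; the new magnesium alkoxide then directs a flanking phenoxide onto the distal benzylic oxirane carbon (the C-3-selective opening of metal-bound 2,3-epoxy alcohols, here 6-endo) with inversion, which sets C-2 as R, keeps the oxirane-derived C-3 as S and closes ring C as the all-equatorial 2,3-trans-3,4-trans diol; phenylboronic acid finally condenses with the peri 4-OH/5-OH pair (Nagata-type benzodioxaborinine formation), a second ring that the 3,4-trans isomer forms with all substituents equatorial and that protects the ionisable benzylic alcohol for isolation.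

Step 7
Reactants: 13 O-4/O-5 cyclic phenylboronate
Product: 14 (2R,3S,4R)-6,8-dimethoxy-2-(3,4,5-trihydroxyphenyl)chromane-3,4,5,7-tetrol (CNP0305400.1)
Conditions: Et3N·3HF (6 equiv), THF, 0 °C to rt, Ar; pH 6 phosphate buffer work-up, Sephadex LH-20
Reagents that add atoms: none
Why: Fluoride-driven cleavage of the three aryl O–Si bonds and fluorolysis of the two B–O bonds (boronate to trifluoroborate) frees the remaining five hydroxyls under non-basic, non-hydrogenolytic conditions that neither oxidise the pyrogallol nor ionise the benzylic C-4 alcohol, and no stereocentre is touched.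

## Compound list

1 | 3,4,5-trihydroxybenzaldehyde | O=Cc1cc(O)c(O)c(O)c1 | starting material
2 | 3,4,5-tris(tert-butyldimethylsilyloxy)benzaldehyde | O=Cc1cc(O[Si](C)(C)C(C)(C)C)c(O[Si](C)(C)C(C)(C)C)c(O[Si](C)(C)C(C)(C)C)c1 | intermediate
3 | (2E)-3-[3,4,5-tris(tert-butyldimethylsilyloxy)phenyl]prop-2-enal | O=C/C=C/c1cc(O[Si](C)(C)C(C)(C)C)c(O[Si](C)(C)C(C)(C)C)c(O[Si](C)(C)C(C)(C)C)c1 | intermediate
4 | (2R,3S)-3-[3,4,5-tris(tert-butyldimethylsilyloxy)phenyl]oxirane-2-carbaldehyde | O=C[C@@H]1O[C@H]1c1cc(O[Si](C)(C)C(C)(C)C)c(O[Si](C)(C)C(C)(C)C)c(O[Si](C)(C)C(C)(C)C)c1 | intermediate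
5 | syringic acid (4-hydroxy-3,5-dimethoxybenzoic acid) | COc1cc(C(=O)O)cc(OC)c1O | starting material
6 | 4-acetoxy-3,5-dimethoxybenzoic acid | COc1cc(C(=O)O)cc(OC)c1OC(C)=O | intermediate
7 | 4-acetoxy-2,6-dibromo-3,5-dimethoxybenzoic acid | COc1c(Br)c(C(=O)O)c(Br)c(OC)c1OC(C)=O | intermediate
8 | 2,6-dibromo-4-hydroxy-3,5-dimethoxybenzoic acid | COc1c(Br)c(C(=O)O)c(Br)c(OC)c1O | intermediate
9 | 2,4,6-trihydroxy-3,5-dimethoxybenzoic acid | COc1c(O)c(C(=O)O)c(O)c(OC)c1O | intermediate
10 | 2,4-dimethoxybenzene-1,3,5-triol | COc1c(O)cc(O)c(OC)c1O | intermediate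
11 | (R)-{(2S,3S)-3-[3,4,5-tris(tert-butyldimethylsilyloxy)phenyl]oxiran-2-yl}(2,4,6-trihydroxy-3,5-dimethoxyphenyl)methanol (present as its magnesium salt) | COc1c(O)c(OC)c(O)c(c1O)[C@@H](O)[C@@H]2O[C@H]2c3cc(O[Si](C)(C)C(C)(C)C)c(O[Si](C)(C)C(C)(C)C)c(O[Si](C)(C)C(C)(C)C)c3 | intermediate
12 | (2R,3S,4R)-6,8-dimethoxy-2-[3,4,5-tris(tert-butyldimethylsilyloxy)phenyl]chromane-3,4,5,7-tetrol | COc1c(O)c(OC)c2c(c1O)[C@@H](O)[C@H](O)[C@@H](c1cc(O[Si](C)(C)C(C)(C)C)c(O[Si](C)(C)C(C)(C)C)c(O[Si](C)(C)C(C)(C)C)c1)O2 | intermediate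
13 | O-4/O-5 cyclic phenylboronate of 12, (2R,3S,4R) | COc1c(O)c(OC)c2c3c1OB(c4ccccc4)O[C@H]3[C@H](O)[C@@H](c5cc(O[Si](C)(C)C(C)(C)C)c(O[Si](C)(C)C(C)(C)C)c(O[Si](C)(C)C(C)(C)C)c5)O2 | intermediate
14 | (2R,3S,4R)-6,8-dimethoxy-2-(3,4,5-trihydroxyphenyl)chromane-3,4,5,7-tetrol | COc1c(O)c(OC)c2c(c1O)[C@@H](O)[C@H](O)[C@@H](c1cc(O)c(O)c(O)c1)O2 | target

## Step count and risk

Total steps: 7. Longest linear sequence: 5 (steps 1, 2, 3, 6, 7).

**Step 6** is the most likely to fail. The magnesium chelate may not override Felkin-type addition (giving a C-4 mixture), 5-exo oxirane opening may compete, and the benzylic alkoxide may ionise and capture a second molecule of 10. The fallback sets out from 12, taken as the crude C-4 epimer mixture with the boronate trap omitted. Both epimers are oxidised at the ortho/para-hydroxybenzylic carbinol with activated MnO2 in CH2Cl2 to the single (2R,3R)-3,5,7-trihydroxy-6,8-dimethoxy-2-[3,4,5-tris(tert-butyldimethylsilyloxy)phenyl]chroman-4-one F1. NaBH4 in THF/MeOH at 0 °C then reduces the ketone to the 3,4-trans diol, as in the classical reduction of 2,3-trans dihydroflavonols. This comes back to the route at 12, which is trapped with PhB(OH)2 to give 13 as before. C-4 is then set by hydride delivery, not by the arylation.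

**Step 5** is the second risk. Double copper hydroxylation next to a hindered carboxylate may stall or give hydrodebromination, and the electron-rich triol can oxidise in hot base. The fallback sets out from 7 and removes the carboxyl first by protodecarboxylation (Ag2CO3 10 mol %, AcOH cat., DMSO, 120 °C) to give 3,5-dibromo-2,6-dimethoxyphenyl acetate F2. F2 is then hydroxylated by palladium-catalysed C–O coupling (Pd2(dba)3, 2-di-tert-butylphosphino-2',4',6'-triisopropylbiphenyl, KOH, 1,4-dioxane/H2O, 100 °C), which also cleaves the acetate. Acidification returns the route at 10.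

**Step 3** is the third risk. The electron-rich epoxy aldehyde may rearrange or hydrate, the ee may be low, and the catalyst sense rests on a model. The fallback sets out from 3. Luche reduction (NaBH4, CeCl3·7H2O, MeOH, 0 °C) gives (2E)-3-[3,4,5-tris(tert-butyldimethylsilyloxy)phenyl]prop-2-en-1-ol F3. Sharpless asymmetric epoxidation (Ti(OiPr)4, L-(+)-diisopropyl tartrate, tBuOOH, 4 Å molecular sieves, CH2Cl2, −20 °C) gives {(2S,3S)-3-[3,4,5-tris(tert-butyldimethylsilyloxy)phenyl]oxiran-2-yl}methanol F4, with the well-established sense for E-cinnamyl alcohols. Parikh–Doering oxidation (SO3·pyridine, DMSO, iPr2NEt, 0 °C) returns the route at 4.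

## Further compounds

F1 | step 6 | (2R,3R)-3,5,7-trihydroxy-6,8-dimethoxy-2-[3,4,5-tris(tert-butyldimethylsilyloxy)phenyl]chroman-4-one | COc1c(O)c(OC)c2c(c1O)C(=O)[C@H](O)[C@@H](c1cc(O[Si](C)(C)C(C)(C)C)c(O[Si](C)(C)C(C)(C)C)c(O[Si](C)(C)C(C)(C)C)c1)O2
F2 | step 5 | 3,5-dibromo-2,6-dimethoxyphenyl acetate | CC(=O)Oc1c(OC)c(Br)cc(Br)c1OC
F3 | step 3 | (2E)-3-[3,4,5-tris(tert-butyldimethylsilyloxy)phenyl]prop-2-en-1-ol | OC/C=C/c1cc(O[Si](C)(C)C(C)(C)C)c(O[Si](C)(C)C(C)(C)C)c(O[Si](C)(C)C(C)(C)C)c1
F4 | step 3 | {(2S,3S)-3-[3,4,5-tris(tert-butyldimethylsilyloxy)phenyl]oxiran-2-yl}methanol | OC[C@@H]1O[C@H]1c1cc(O[Si](C)(C)C(C)(C)C)c(O[Si](C)(C)C(C)(C)C)c(O[Si](C)(C)C(C)(C)C)c1
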